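The operator ran one recipe three times and stopped it at three different times.

all flasks: substrate 2.0 mM; reagent 0.500 equiv; free catalyst 7.7 mol%

| run | time |
|---|---|
| Saturday's | 25 s |
| Sunday's | 100 s |
| Monday's | 50 s |

    reagent + free catalyst → catalyst intermediate A (k1 = 4600 M⁻¹ s⁻¹)
    catalyst intermediate A → by-product + catalyst intermediate B (k2 = 370 s⁻¹)
    substrate + catalyst intermediate B ⇌ catalyst intermediate C (K3 = 95 M⁻¹, k3 = 1500 M⁻¹ s⁻¹)
    catalyst intermediate C → free catalyst + target (k4 = 27 s⁻¹)
    target + by-product → side product (k5 = 33 M⁻¹ s⁻¹)

1. which of the two there is more of at the end, Saturday's (target / side product)
2. which of the two there is more of at the end, Sunday's (target / side product)
3. which of the two there is more of at the end, Monday's (target / side product)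
4. how much target is there at the end, in percent of the substrate charged: Saturday's
5. how much target is there at the end, in percent of the substrate charged: Sunday's
6. how much target is there at the end, in percent of the substrate charged: Monday's

I reckoned by hand before anything else. Each turn of the catalyst spent one reagent and one substrate and gave one by-product and one target. The reagent charge of 1.00 mM was less than the substrate charge, so reagent was the limiting reagent. Target plus side product could therefore reach 50.0% of the substrate charged.

Target and by-product were made in equal amounts, and they then met in one second-order step. That gave me one number for Saturday's flask, 0.825. I called it the spoilage number, the constant of the loss step times the limiting charge times the time. For Sunday's it was 3.30, and for Monday's 1.65.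

The number says how far the loss has gone. At 1 target and side product stand equal, and that symmetric case is the zero of the scale. Below it target leads, above it side product leads. The target left is the cap divided by one plus the number.

So I read Saturday's as target at 27.4%. Sunday's came out as side product with 11.6% target. Monday's came out as side product with 18.9% target.

Was one number enough? It starts the clock with the whole reagent charge already turned over. The pseudo-first-order half-life of reagent by step 1 alone, with free catalyst held at its charge in Saturday's flask, was 0.98 s. My number put the equal point at 30.3 s, which is far longer. I let the number stand and expected my percentages to run a little low.

The forecast gave the same marks: target, side product, side product. Its target figures were 29.5%, 12% and 19.8%, each above mine. Its ground was that “the target simply decays by equal-concentration second-order reaction with the by-product”.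

The simulation gave 30.4% target on Saturday's, 12.1% on Sunday's and 20.2% on Monday's. Saturday's ended with target ahead, Sunday's with side product ahead, and Monday's with side product ahead. In Saturday's flask reagent stood at 0.469% of its charge at 12.5 s, and at the end side product over target read 0.647, below the spoilage number of 0.825. A further flask, like Monday's but with 2.00 equiv of reagent, kept 0.087% of its substrate, so substrate was the limiting charge. Its spoilage number was 3.30, which puts target at 23.3% of the substrate charged. That flask held 25.6% target.

The numbers of this flask are assumed.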